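The product excess, left-handed product minus right-handed product over their sum, is what both flasks are asked for.

| flask | left-handed substrate | right-handed substrate | reagent | remark | time |
|---|---|---|---|---|---|
| alder | 0.29 M | 0.29 M | 4.3 equiv | run made earlier |  |
| Monday's | 0.29 M | 0.29 M | 3.00 equiv |  | 6.0 min |
| Tuesday's | 0.29 M | 0.29 M | 9.00 equiv |  | 4.0 min |

alder run (percent of the left-handed substrate and right-handed substrate together charged)

| time / min | left-handed product / % | right-handed product / % |
|---|---|---|
| 0.417 | 2.9 | 1.6 |
| 1.00 | 7.2 | 1.6 |
| 2.00 | 12.0 | 5.0 |
| 3.00 | 15.6 | 7.2 |
| 4.00 | 19.4 | 9.9 |

(scatter of a reading: 1 percentage point)

- reagent is single-handed; left-handed substrate and right-handed substrate are mirror images of each other, charged as a racemate, each of them at the stated concentration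
- candidate steps: reagent -> decomposition product; left-handed substrate <-> right-handed substrate; left-handed product <-> right-handed product; reagent + right-handed substrate -> right-handed product; reagent + left-handed substrate -> left-handed product
- an excess is below zero if the other one leads
- the handed part of reagent does not stay in what it makes, so the products of the two hands are mirror images too

- which of the two ends with the higher excess of left-handed product over right-handed product ("neither" if they lie within 2 percentage points) (Monday's / Tuesday's / neither)
- excess of left-handed product over right-handed product at the end, Monday's
- excess of left-handed product over right-handed product at the end, Tuesday's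

What does the excess do within one flask? In the alder run it stands at 41.2% after 2.00 min and is lower, 32.4%, after 4.00 min, while both products keep growing. I read this as fresh product arriving at a steady rate and a steady excess while older product racemizes, first-order, through left-handed product <-> right-handed product. Excess times time then levels off exponentially, and these two readings give a fade time, the time in which product excess left to itself falls by a factor e, of 3.61 min.

Does reagent shift this? More reagent speeds the making of both products in one proportion, and the fade step contains no reagent. So, neglecting the loss of substrate, excess depends on time.

Tuesday's, stopped at 4.0 min, should then stand near the alder value of 32.4%. Monday's, at 6.0 min, comes to 26.2%. That gap of 6.2 percentage points is wider than the margin, so Tuesday's should lead.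

The forecast gave 34% for Monday's and 29% for Tuesday's, with Monday's ahead (“Monday stays ahead, but only modestly”), an order that differs from mine.

    reagent → decomposition product (k = 5.60 × 10⁻⁵ min⁻¹)
    left-handed substrate ⇌ right-handed substrate (k = 11.0 min⁻¹)
    left-handed product ⇌ right-handed product (k = 0.180 min⁻¹)
    reagent + right-handed substrate → right-handed product (k = 0.0310 L mol⁻¹ min⁻¹)
    reagent + left-handed substrate → left-handed product (k = 0.130 L mol⁻¹ min⁻¹)

Tuesday's leads with 29.1% against 22.7% for Monday's, the order the fade time gave, at 3.3 points and 3.5 points below my two values. In Tuesday's the two products relax into each other with a half-life of 1.93 min, counted for that step by itself with both ways together, and the 4.0 min of that flask are twice that. Tuesday's flask, read instead at 2.5 min, holds an excess of 38.6%; the fade time, applied to the alder reading, gives 38.7%.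

All runs were computed for an exercise; the scatter is artificial.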